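The next run goes to epsilon at 30 °C, and one time, the fill time, places each flask against the 8.0 h it gets.

| setting | grey | amber | ochre | theta | eta | epsilon | delta |
|---|---|---|---|---|---|---|---|
| Q | 0.028 M | 0.044 M | 0.020 M | 0.020 M | 0.020 M | 0.020 M | 0.020 M |
| X | 0.012 M | 0.012 M | 0.012 M | 0.0120 M | 0.0120 M | 0.0120 M | 0.0120 M |
| E | 0.40 mM | 0.40 mM | 0.20 mM | 0.400 mM | 0.400 mM | 0.400 mM | 0.400 mM |
| temperature | −5 °C | 45 °C | −5 °C | 0 °C | 60 °C | 30 °C | 90 °C |
| remark | run made earlier | run made earlier | run made earlier |  |  |  |  |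
| time |  |  |  | 8.0 h | 8.0 h | 8.0 h | 8.0 h |

grey run (percent of the Q charged)

| time / h | G / % | Q / % |
|---|---|---|
| 2.00 | 0.1 | 99.8 |
| 4.00 | 0.3 | 100.1 |
| 6.00 | 0.6 | 99.7 |
| 8.00 | 0 | 99.8 |
| 10.0 | 0.7 | 99.6 |

amber run (percent of the Q charged)

| time / min | G / % | Q / % |
|---|---|---|
| 5.00 | 0.6 | 99.2 |
| 15.0 | 2.5 | 97.7 |
| 25.0 | 3.7 | 95.2 |
| 40.0 | 5.3 | 94.1 |
| 60.0 | 7.1 | 91.7 |

ochre run (percent of the Q charged)

| time / h | G / % | Q / % |
|---|---|---|
| 0.833 | 0.3 | 99.9 |
| 1.33 | 0.3 | 100.0 |
| 2.50 | 0.5 | 99.6 |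
| 5.00 | 1.1 | 99.4 |
| 10.0 | 1.1 | 99.6 |

(scatter of a reading: 0.3 percentage points)

- the flask with the highest amount of G, in percent of the Q charged ("all alike" if they lie within 1.5 percentage points) (theta / eta / epsilon / delta / all alike)
- final G, as a percentage of the Q charged, in theta
- final G, as a percentage of the Q charged, in eta
- final G, as a percentage of the Q charged, in epsilon
- final G, as a percentage of the Q charged, in delta

In these flasks X is the smaller charge, and E may take its own charge of X. This leaves G a room of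

room = (X charged − E charged)/Q charged = 58.0%.

Amber, grey and ochre share the same [X]. Amber starts at 0.100 h⁻¹ of the Q charged. Grey and ochre end at 0.7% and 1.1%, a gap near the scatter although [Q] and [E] differ, so their mean gives 9.00 × 10⁻⁴ h⁻¹. Grey to amber spans 10/3 of the step from 30 °C to 45 °C, so one such step multiplies the rate by

F = 4.11.

The fill time, the time in which the room would fill at the starting rate, is at 45 °C

room/rate = 5.80 h.

One step either way gives 23.8 h in epsilon and 1.41 h in eta. The crossing, where fill time equals run time, therefore lies between 30 °C and 45 °C. Below it G follows the clock, pseudo-first-order in X with [Q] taken as steady: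

G = room × (1 − exp(−t/fill)) = 16.5% in epsilon.

Above the crossing this line need not hold. Late in amber, G gains 0.0540 h⁻¹, which is 54.0% of the starting reading, while the readings leave 74.0% of the X. So the gain there falls faster than X does, as far as the scatter shows. The line would put eta at 57.8%, but eta lies above the crossing, where the line need not hold, while epsilon lies below it, so epsilon is the choice.

The forecast, a little below this reckoning for epsilon, names epsilon, with 1.2% in theta, 11% in eta, 15% in epsilon and 6% in delta: “Epsilon is the likely best, but this is uncertain.”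

Epsilon gives 15.1%, the highest of the flasks, against 0.846% in theta, 9.76% in eta and 0.125% in delta, and it stands 1.4 percentage points under the reckoning. At 8.00 h epsilon still holds 69.8% of its X, and its G stands at 30.6% after 80.0 h. Eta, with its fill time of 1.41 h, holds G 14.9% at 4.00 h and less at 8.00 h, 9.76%.

    Q + X ⇌ G (K = 50.2 M⁻¹, k = 0.00835 M⁻¹ s⁻¹, Ea = 73.0 kJ mol⁻¹, ΔH = −65.0 kJ mol⁻¹)
    Q + X ⇌ J (K = 14000 M⁻¹, k = 1.53 × 10⁻⁴ M⁻¹ s⁻¹, Ea = 62.0 kJ mol⁻¹, ΔH = −26.0 kJ mol⁻¹)
    Q + G → D (k = 0.00153 M⁻¹ s⁻¹, Ea = 74.0 kJ mol⁻¹)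
    X + E → Z (k = 0.708 M⁻¹ s⁻¹, Ea = 43.0 kJ mol⁻¹)
    G → L (k = 4.38 × 10⁻⁵ s⁻¹, Ea = 118 kJ mol⁻¹)
    (constants at 60 °C)

A flask like epsilon kept at 45 °C has a fill time of 5.80 h, just under the run and nearer the crossing, and the line gives 43.4%. That flask gives 25.3%, more than epsilon and less than the line, with D at 6.73% and L at 3.11% beside it.

(The runs are calculated with made-up constants; scatter was added.)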